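**Conventions, one correction and one assumption**

- Locants: unit 1 is the dihydrobenzofuran fused to ring A (O1, C2, C3, C3a–C7a); unit 2 is the one fused to ring B (primed locants); ring C is the 3,5-dioxygenated ring on C3′.
- Correction: the target has seven phenolic hydroxyls, so its fully methylated form (28, identical with A1 below) is a heptamethyl ether with seven OCH3 groups, not a hexamethyl ether. The bromide 26 is the hexamethyl ether.
- Assumption: the (R)-configured pyridine-oxazoline ligand is taken to give the (S)-flavanone, by analogy with cyclic enones. If the sense proved the reverse, the two ligand antipodes would change places between steps 5 and 10 and nothing else would change.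

## Structural features

The target is a resveratrol trimer with seven free phenols, two trans-2,3-diaryl-2,3-dihydrobenzofurans and one (E)-4-hydroxystyryl arm. Ring A carries the styryl arm at C6, a hydroxyl at C4 and the fused dihydrofuran; C2 bears a 4-hydroxyphenyl ring and C3 is bonded to C6′ of ring B. Ring B is in turn the benzo ring of the second dihydrobenzofuran, whose C2′ bears a 4-hydroxyphenyl ring and whose C3′ bears ring C. There are four stereocentres in two vicinal trans pairs, C2/C3 (R,R) and C2′/C3′ (S,S); ring B separates the pairs, so neither can control the other and each absolute sense needs its own source. The fragile elements are the two benzylic C2–O and C2′–O bonds (para-oxygenated, hence easily ionised by acid), the electron-rich stilbene (acid, oxidants, light) and the free polyphenol itself. The real difficulty is the two sp3–sp2 bonds C3–C6′ and C3′–C1 of ring C: both aryl carbons are meta to the oxygens of their rings, out of reach of Friedel–Crafts chemistry, and both bonds must be formed trans to a neighbouring aryl group. The key step exploits the fact that each unit (benzo ring, O1, C2, C3) is a flavanone skeleton less one ring atom. C2 with its aryl group is the flavanone stereocentre; the C3–C3a bond arises when the benzo ring shifts from the carbonyl carbon to C3; the extruded carbon remains on C3 as an ester that can later be exchanged for an aryl group. Rings A and B carry the same substituents at that stage, so one flavanone constitution, in its two enantiomeric forms, serves both units.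

## Logic of the disconnections

**29 ⇒ 28.** The seven O–CH3 bonds are cut. The free heptaphenol is oxidation-prone and incompatible with the organometallic steps, whereas in 28 every oxygen comes from a purchasable methoxy building block. The gain is that no protecting-group step is needed anywhere. The demand is one global ether cleavage that spares the two benzylic C–O bonds and the alkene.

**28 ⇒ 26 + 27.** The C6–alkenyl bond is cut. It is an unhindered sp2–sp2 bond, and the alkene geometry can be bought with 27. This keeps the stilbene out of every oxidative, acidic and radical step. The forward step must couple an electron-rich aryl bromide with retention of the E geometry.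

**26 ⇒ 23 + 17 (through 25).** The C3–C6′ bond between the units is cut. C6′ is meta to both oxygens of ring B, so the bond is best made from an aryl nucleophile at C6′ and a radical at C3. The cut gives two pieces of similar size, each with one trans pair. The forward step must set C3 trans to C2 under substrate control, tolerate the C6 bromide of 23, and allow 25 to be formed from 17 without deprotonation at its benzylic positions.

**17 ⇒ 13 + 14 (through 16).** The C3′–aryl bond to ring C is cut for the same reason: ring C is attached through a carbon meta to both its oxygens. Unit 2 is reduced to a carboxylic acid derivative and a simple aryl bromide. The demands are those of the previous cut in an easier setting.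

**13 ⇒ 12 ⇒ 11 and 23 ⇒ 22 ⇒ 21.** Only the acyl C–O bonds change (redox-active ester to acid to methyl ester). This is the functional-group price of using the ester that the ring contraction delivers. The forward steps must not open the dihydrofuran by β-elimination.

**11 ⇒ 8 and 21 ⇒ 18.** The C3–C3a bond is cut and the benzo ring is returned to the ester carbon, which becomes the ring carbonyl C4 again. A vicinal stereo pair is thereby reduced to the single C2 centre of 8 (or 18), and the ester that results in the forward sense is exactly the radical precursor needed above. The forward step must make the benzo ring migrate in preference to the C2 aryl group, give the trans product, and not ionise the C2–O bond.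

**8 and 18 ⇒ 6 + 7.** The C2–aryl bond is cut. The only stereogenic event of each series becomes a catalytic conjugate addition in which the two series differ solely in the ligand antipode. One achiral intermediate, 6, therefore serves both units. The forward step must be highly enantioselective and leave the aryl bromide untouched.

**6 ⇒ 4.** The O1–C2 and C2–C3 bonds are cut, removing the one-carbon unit C2. What remains is an ortho-hydroxyaryl methyl ketone. The forward step is a condensation and cyclisation with a formyl equivalent.

**4 ⇒ 3 ⇒ 2 ⇒ 1.** One O–CH3 bond is cut (the one next to the carbonyl), then the C–CH3 bond of the acetyl group after an oxidation-state change. This leads to 1, in which bromine para to the carbonyl carbon and two ortho oxygens are already in place. That pattern is not the one favoured by electrophilic substitution of 14. The forward demand is a selective mono-demethylation, which chelation makes easy.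

## Other disconnections considered

**Alternative 1:** The cut is at O1–C2 and O1′–C2′ of A1 (identical with 28), leading back to the open-chain diphenol diol A2. In the forward step acid ionises both 4-methoxybenzylic alcohols of A2 and each cation is captured by the neighbouring phenol of ring A or ring B.
- In its favour: both heterocycles form in one late operation; the cations are well stabilised; the carbinol configurations are irrelevant because closure is stereoconvergent toward the trans rings; no oxidant or organometallic is needed.
- Against it here: the stereochemical burden moves to the isolated C3 and C3′ centres of A2, each a carbon bearing two different aryl rings, for which there is no simple asymmetric entry. The cations would also form in the presence of the stilbene and of ring C, which are competent π-nucleophiles, so carbocyclisation may compete.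
- Comparison: in ring-forming economy (two rings in one step) and in atom economy this alternative is the better of the two. In relative (trans) control it is the equal of the chosen plan, since both rely on the substrate. In absolute control it is weaker, because the chosen plan draws each pair from one catalytically set centre. Its overall step count would probably be higher because A2 is hard to make.

**Alternative 2:** The cut removes ring B (C3a′–C4′, C7′–C7a′, C4′–C5′), leading from A3 back to the cyclobutenone A4 and the siloxyalkyne A5. In the forward step heating opens A4 to a vinylketene, which adds A5 by [2+2]; four-electron ring opening, six-electron electrocyclisation and tautomerisation then give the phenol A3.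
- In its favour: the awkward substitution pattern of ring B is built regiospecifically without metals. The C3–C6′ bond is present from the start, so no excess of an advanced arylmetal is needed; on this point it is better than step 14 of the chosen plan. The aryl bromide is untouched, which is also better than a nickel step.
- Against it here: A4 needs several steps from a unit 1 acid, and its C3–H is vinylogously acidic under prolonged heating. More seriously, A3 still lacks C2′ with its aryl group, so the C2′/C3′ pair must be created afterwards with nothing to relate its absolute sense to unit 1.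
- Comparison: structurally and mechanistically the pericyclic cascade is an elegant and equal answer to the inter-unit bond. In stereocontrol and step economy the chosen plan is stronger, because it sets unit 2 from a single flavanone centre before the union.

**Alternative 3:** The cut is at C6–C7 of ring A, leading from A6 back to the 2-methyl-4,5-dihydrofuran diketone A7. In the forward step base forms the vinylogous enolate at the methyl group of A7; it adds to the cinnamoyl carbonyl, and dehydration plus enolisation of the C4 ketone aromatise ring A.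
- In its favour: the styryl arm arrives with ring A, so no late palladium coupling and no aryl halide are needed; on this point it is better than the chosen plan. The C4 hydroxyl emerges distinguished from the six methyl ethers. The cascade is redox-neutral.
- Against it here: A7 is a long and sensitive precursor. It is a non-aromatic trans-2,3-disubstituted dihydrofuran already carrying unit 2, with an epimerisable C3 and no simple enantioselective construction. Its enone and 1,3-diketone offer competing conjugate addition, O-cyclisation and retro-Claisen pathways.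
- Comparison: the late stage is mechanistically the equal of a Suzuki coupling in reliability of bond formation. The chosen plan is clearly shorter, since ring A is bought aromatic, and unit 2 would still need the ring contraction or a substitute.

Key step: step 6

## Route

Step 1
Reactants: 1 4-bromo-2,6-dimethoxybenzaldehyde
Product: 2 (±)-1-(4-bromo-2,6-dimethoxyphenyl)ethan-1-ol
Conditions: MeMgBr, THF, 0 °C; aq. NH4Cl
Reagents that add atoms: methylmagnesium bromide, C[Mg]Br
Why: Grignard addition to the aldehyde; MeMgBr does not exchange with the aryl bromide at 0 °C, and the racemic carbinol centre is removed in step 2.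

Step 2
Reactants: 2 (±)-1-(4-bromo-2,6-dimethoxyphenyl)ethan-1-ol
Product: 3 1-(4-bromo-2,6-dimethoxyphenyl)ethan-1-one
Conditions: Dess–Martin periodinane, CH2Cl2, rt
Reagents that add atoms: none
Why: Dess–Martin oxidation of a hindered secondary benzylic alcohol under near-neutral conditions; nothing else in 2 is oxidisable.

Step 3
Reactants: 3 1-(4-bromo-2,6-dimethoxyphenyl)ethan-1-one
Product: 4 1-(4-bromo-2-hydroxy-6-methoxyphenyl)ethan-1-one
Conditions: BCl3 (1.2 equiv), CH2Cl2, −78 → 0 °C; H2O
Reagents that add atoms: none
Why: Chelation-controlled ether cleavage: BCl3 bridges the ketone oxygen and one ortho methoxy group and cleaves only that O–CH3 bond; the resulting boron chelate occupies the carbonyl, so the second (equivalent) methoxy group is not activated.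

Step 4
Reactants: 4 1-(4-bromo-2-hydroxy-6-methoxyphenyl)ethan-1-one
Product: 6 7-bromo-5-methoxy-4H-chromen-4-one, via enaminone 5 (not isolated)
Conditions: Me2NCH(OMe)2, toluene, 100 °C; then conc. HCl, CH2Cl2, rt
Reagents that add atoms: N,N-dimethylformamide dimethyl acetal, COC(OC)N(C)C
Why: Enaminone chromone synthesis: the methyl ketone condenses with the amide acetal, and acid-promoted addition of the phenol to the enaminone with loss of dimethylamine closes the pyranone; the reagent supplies C2.

Step 5
Reactants: 6 7-bromo-5-methoxy-4H-chromen-4-one; 7 4-methoxyphenylboronic acid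
Product: 8 (S)-7-bromo-5-methoxy-2-(4-methoxyphenyl)chroman-4-one
Conditions: Pd(OCOCF3)2 (5 mol %), (R)-t-BuPyOx (6 mol %), NH4PF6 (30 mol %), H2O (5 equiv), ClCH2CH2Cl, 60 °C
Reagents that add atoms: none
Why: Catalytic asymmetric conjugate addition of an arylboronic acid to a chromone (transmetalation to cationic divalent palladium, enantio-determining carbopalladation of C2=C3, protonolysis of the palladium enolate); the C2 centre is set by the pyridine-oxazoline ligand. The catalyst stays divalent, so the aryl bromide is not engaged.

Step 6
Reactants: 8 (S)-7-bromo-5-methoxy-2-(4-methoxyphenyl)chroman-4-one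
Product: 11 methyl (2S,3S)-6-bromo-4-methoxy-2-(4-methoxyphenyl)-2,3-dihydrobenzofuran-3-carboxylate, via enol ether 9 (not isolated), via iodane ketal 10 (not isolated)
Conditions: PhI(OAc)2 (1.2 equiv), conc. H2SO4 (2 equiv), HC(OMe)3, 0 °C → rt; aq. NaHCO3
Reagents that add atoms: trimethyl orthoformate, COC(OC)OC; water (work-up), O
Why: Acid and orthoformate convert ketone 8 into enol ether 9, whose C3 attacks the activated trivalent iodine reagent on the face away from the C2 aryl group, and methanol adds to the oxocarbenium carbon to give the 2,3-trans iodane ketal 10. The doubly ortho-oxygenated benzo ring then shifts from C4 to C3 anti to the departing iodine, which leaves as iodobenzene, and the resulting dimethoxycarbenium ion is hydrolysed to the methyl ester on work-up. The closest known reaction type is the oxidative ring contraction of flavanones and other cyclic aryl ketones by trivalent iodine reagents or thallium trinitrate in trimethyl orthoformate. The five-membered ring is closed by a 1,2-aryl shift through a bridged phenonium-like transition state (a semipinacol-type contraction), which forms C3–C3a at the expense of the six-membered ring, and not by a cyclisation. C2 is a spectator and keeps the configuration set in step 5; the new C3 centre is set by the substrate, because iodination anti to the aryl group and migration with inversion place the ester trans to it, and trans is also the more stable epimer. The step needs migration of the benzo ring in preference to migration of the C2 anisyl group or simple elimination (which would lead to aromatised chromones); the 5-methoxy group and the ring oxygen raise the migratory aptitude of the benzo ring and the ketal oxygens stabilise the cation that develops at C4. Low temperature and a short exposure to acid protect the benzylic C2–O bond.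

Step 7
Reactants: 11 methyl (2S,3S)-6-bromo-4-methoxy-2-(4-methoxyphenyl)-2,3-dihydrobenzofuran-3-carboxylate
Product: 12 (2S,3S)-6-bromo-4-methoxy-2-(4-methoxyphenyl)-2,3-dihydrobenzofuran-3-carboxylic acid
Conditions: LiOH·H2O, THF/MeOH/H2O, rt; then 1 M HCl
Reagents that add atoms: lithium hydroxide, [Li+].[OH-]
Why: Ester saponification; enolisation at C3 is harmless because trans is the stable epimer and C3 is reset in step 9. Ring opening by loss of the phenoxide is the reverse of a 5-endo-trig closure and is stereoelectronically slow.

Step 8
Reactants: 12 (2S,3S)-6-bromo-4-methoxy-2-(4-methoxyphenyl)-2,3-dihydrobenzofuran-3-carboxylic acid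
Product: 13 1,3-dioxoisoindolin-2-yl (2S,3S)-6-bromo-4-methoxy-2-(4-methoxyphenyl)-2,3-dihydrobenzofuran-3-carboxylate
Conditions: N-hydroxyphthalimide, N,N′-diisopropylcarbodiimide, DMAP (cat.), CH2Cl2, rt
Reagents that add atoms: N-hydroxyphthalimide, ON1C(=O)c2ccccc2C1=O
Why: Carbodiimide (Steglich-type) esterification gives the redox-active N-acyloxyphthalimide, which can be isolated by filtration through silica.

Step 9
Reactants: 13 1,3-dioxoisoindolin-2-yl (2S,3S)-6-bromo-4-methoxy-2-(4-methoxyphenyl)-2,3-dihydrobenzofuran-3-carboxylate; 14 1-bromo-3,5-dimethoxybenzene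
Product: 17 (2S,3S)-6-bromo-3-(3,5-dimethoxyphenyl)-4-methoxy-2-(4-methoxyphenyl)-2,3-dihydrobenzofuran, via aryllithium 15 (not isolated), via arylzinc chloride 16 (not isolated)
Conditions: 14 (3 equiv), n-BuLi, THF, −78 °C; ZnCl2, −78 °C → rt; then 13, NiCl2·glyme (20 mol %), 4,4′-di-tert-butyl-2,2′-bipyridine (40 mol %), THF/DMF, rt
Reagents that add atoms: none
Why: Nickel-catalysed decarboxylative Negishi-type arylation of a redox-active ester: single-electron reduction of 13 releases CO2 and phthalimide anion, and the benzylic C3 radical is captured by aryl-nickel and reductively eliminated. C3 is reset under substrate control, the aryl group entering the planar radical on the face away from the C2 anisyl group to give the trans (2S,3S) product. The electron-rich aryl bromide should react with low-valent nickel more slowly than the redox-active ester at room temperature.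

Step 10
Reactants: 6 7-bromo-5-methoxy-4H-chromen-4-one; 7 4-methoxyphenylboronic acid
Product: 18 (R)-7-bromo-5-methoxy-2-(4-methoxyphenyl)chroman-4-one
Conditions: Pd(OCOCF3)2 (5 mol %), (S)-t-BuPyOx (6 mol %), NH4PF6 (30 mol %), H2O (5 equiv), ClCH2CH2Cl, 60 °C
Reagents that add atoms: none
Why: The same asymmetric conjugate addition as in step 5 with the enantiomeric ligand, which sets C2 in the opposite sense for unit 1.

Step 11
Reactants: 18 (R)-7-bromo-5-methoxy-2-(4-methoxyphenyl)chroman-4-one
Product: 21 methyl (2R,3R)-6-bromo-4-methoxy-2-(4-methoxyphenyl)-2,3-dihydrobenzofuran-3-carboxylate, via enol ether 19 (not isolated), via iodane ketal 20 (not isolated)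
Conditions: PhI(OAc)2 (1.2 equiv), conc. H2SO4 (2 equiv), HC(OMe)3, 0 °C → rt; aq. NaHCO3
Reagents that add atoms: trimethyl orthoformate, COC(OC)OC; water (work-up), O
Why: The oxidative 1,2-aryl shift and ring contraction of step 6 in the mirror-image series; C2 (R) directs iodination and migration so that the ester ends up trans.

Step 12
Reactants: 21 methyl (2R,3R)-6-bromo-4-methoxy-2-(4-methoxyphenyl)-2,3-dihydrobenzofuran-3-carboxylate
Product: 22 (2R,3R)-6-bromo-4-methoxy-2-(4-methoxyphenyl)-2,3-dihydrobenzofuran-3-carboxylic acid
Conditions: LiOH·H2O, THF/MeOH/H2O, rt; then 1 M HCl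
Reagents that add atoms: lithium hydroxide, [Li+].[OH-]
Why: Ester saponification as in step 7.

Step 13
Reactants: 22 (2R,3R)-6-bromo-4-methoxy-2-(4-methoxyphenyl)-2,3-dihydrobenzofuran-3-carboxylic acid
Product: 23 1,3-dioxoisoindolin-2-yl (2R,3R)-6-bromo-4-methoxy-2-(4-methoxyphenyl)-2,3-dihydrobenzofuran-3-carboxylate
Conditions: N-hydroxyphthalimide, N,N′-diisopropylcarbodiimide, DMAP (cat.), CH2Cl2, rt
Reagents that add atoms: N-hydroxyphthalimide, ON1C(=O)c2ccccc2C1=O
Why: Carbodiimide esterification to the redox-active ester as in step 8.

Step 14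
Reactants: 23 1,3-dioxoisoindolin-2-yl (2R,3R)-6-bromo-4-methoxy-2-(4-methoxyphenyl)-2,3-dihydrobenzofuran-3-carboxylate; 17 (2S,3S)-6-bromo-3-(3,5-dimethoxyphenyl)-4-methoxy-2-(4-methoxyphenyl)-2,3-dihydrobenzofuran
Product: 26 (2R,3R)-6-bromo-3-[(2S,3S)-3-(3,5-dimethoxyphenyl)-4-methoxy-2-(4-methoxyphenyl)-2,3-dihydrobenzofuran-6-yl]-4-methoxy-2-(4-methoxyphenyl)-2,3-dihydrobenzofuran, via aryllithium 24 (not isolated), via arylzinc chloride 25 (not isolated)
Conditions: 17 (2 equiv), n-BuLi, THF, −78 °C; ZnCl2, −78 °C → rt; then 23, NiCl2·glyme (20 mol %), 4,4′-di-tert-butyl-2,2′-bipyridine (40 mol %), THF/DMF, rt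
Reagents that add atoms: none
Why: The decarboxylative Negishi-type coupling of step 9 used as the fragment union; bromine–lithium exchange at −78 °C with immediate transmetalation to zinc outruns deprotonation at the benzylic positions of 17. C3 of unit 1 is set trans to the C2 anisyl group by the same substrate control, the stereocentres of 25 are spectators, and the bromide of 23 is kept for step 15.

Step 15
Reactants: 26 (2R,3R)-6-bromo-3-[(2S,3S)-3-(3,5-dimethoxyphenyl)-4-methoxy-2-(4-methoxyphenyl)-2,3-dihydrobenzofuran-6-yl]-4-methoxy-2-(4-methoxyphenyl)-2,3-dihydrobenzofuran; 27 (E)-[2-(4-methoxyphenyl)ethenyl]boronic acid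
Product: 28 (2R,3R)-3-[(2S,3S)-3-(3,5-dimethoxyphenyl)-4-methoxy-2-(4-methoxyphenyl)-2,3-dihydrobenzofuran-6-yl]-4-methoxy-2-(4-methoxyphenyl)-6-[(E)-2-(4-methoxyphenyl)ethenyl]-2,3-dihydrobenzofuran
Conditions: PdCl2(dppf) (5 mol %), K2CO3, 1,4-dioxane/H2O, 80 °C
Reagents that add atoms: none
Why: Suzuki–Miyaura coupling of the aryl bromide with an (E)-alkenylboronic acid; transmetalation and reductive elimination retain the alkene geometry, so the (E)-stilbene forms without the regio- and stereochemical ambiguity of a Heck reaction.

Step 16
Reactants: 28 (2R,3R)-3-[(2S,3S)-3-(3,5-dimethoxyphenyl)-4-methoxy-2-(4-methoxyphenyl)-2,3-dihydrobenzofuran-6-yl]-4-methoxy-2-(4-methoxyphenyl)-6-[(E)-2-(4-methoxyphenyl)ethenyl]-2,3-dihydrobenzofuran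
Product: 29 (2R,3R)-3-[(2S,3S)-3-(3,5-dihydroxyphenyl)-4-hydroxy-2-(4-hydroxyphenyl)-2,3-dihydrobenzofuran-6-yl]-2-(4-hydroxyphenyl)-6-[(E)-2-(4-hydroxyphenyl)ethenyl]-2,3-dihydrobenzofuran-4-ol
Conditions: BBr3 (excess), CH2Cl2, −78 → 0 °C, exclusion of light; then MeOH, H2O
Reagents that add atoms: none
Why: Lewis-acid cleavage of all seven aryl methyl ethers (complexation at oxygen, bromide attack at methyl) at low temperature. None of the four stereocentres is enolisable, and both trans pairs are the thermodynamically preferred arrangements, so a reversible opening at C2–O would reclose to the same isomers.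

## Compound list

1 | 4-bromo-2,6-dimethoxybenzaldehyde | COc1cc(Br)cc(OC)c1C=O | starting material
2 | (±)-1-(4-bromo-2,6-dimethoxyphenyl)ethan-1-ol | COc1cc(Br)cc(OC)c1C(C)O | intermediate
3 | 1-(4-bromo-2,6-dimethoxyphenyl)ethan-1-one | COc1cc(Br)cc(OC)c1C(C)=O | intermediate
4 | 1-(4-bromo-2-hydroxy-6-methoxyphenyl)ethan-1-one | COc1cc(Br)cc(O)c1C(C)=O | intermediate
5 | (E)-1-(4-bromo-2-hydroxy-6-methoxyphenyl)-3-(dimethylamino)prop-2-en-1-one | COc1cc(Br)cc(O)c1C(=O)/C=C/N(C)C | intermediate
6 | 7-bromo-5-methoxy-4H-chromen-4-one | O=c1ccoc2cc(Br)cc(OC)c12 | intermediate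
7 | 4-methoxyphenylboronic acid | COc1ccc(B(O)O)cc1 | starting material
8 | (S)-7-bromo-5-methoxy-2-(4-methoxyphenyl)chroman-4-one | Brc1cc(OC)c2c(c1)O[C@H](c1ccc(OC)cc1)CC2=O | intermediate
9 | (S)-7-bromo-4,5-dimethoxy-2-(4-methoxyphenyl)-2H-chromene | Brc1cc(OC)c2c(c1)O[C@H](c1ccc(OC)cc1)C=C2OC | intermediate
10 | (2R,3R)-3-[acetoxy(phenyl)-λ3-iodanyl]-7-bromo-4,4,5-trimethoxy-2-(4-methoxyphenyl)chromane (iodine trans to the C2 aryl group; C2 arranged as in 8) | Brc1cc(OC)c2c(c1)O[C@H](c1ccc(OC)cc1)[C@@H](I(OC(C)=O)c1ccccc1)C2(OC)OC | intermediate
11 | methyl (2S,3S)-6-bromo-4-methoxy-2-(4-methoxyphenyl)-2,3-dihydrobenzofuran-3-carboxylate | Brc1cc(OC)c2c(c1)O[C@H](c1ccc(OC)cc1)[C@H]2C(=O)OC | intermediate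
12 | (2S,3S)-6-bromo-4-methoxy-2-(4-methoxyphenyl)-2,3-dihydrobenzofuran-3-carboxylic acid | Brc1cc(OC)c2c(c1)O[C@H](c1ccc(OC)cc1)[C@H]2C(=O)O | intermediate
13 | 1,3-dioxoisoindolin-2-yl (2S,3S)-6-bromo-4-methoxy-2-(4-methoxyphenyl)-2,3-dihydrobenzofuran-3-carboxylate | Brc1cc(OC)c2c(c1)O[C@H](c1ccc(OC)cc1)[C@H]2C(=O)ON1C(=O)c2ccccc2C1=O | intermediate
14 | 1-bromo-3,5-dimethoxybenzene | COc1cc(Br)cc(OC)c1 | starting material
15 | (3,5-dimethoxyphenyl)lithium | [Li]c1cc(OC)cc(OC)c1 | intermediate
16 | (3,5-dimethoxyphenyl)zinc chloride | Cl[Zn]c1cc(OC)cc(OC)c1 | intermediate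
17 | (2S,3S)-6-bromo-3-(3,5-dimethoxyphenyl)-4-methoxy-2-(4-methoxyphenyl)-2,3-dihydrobenzofuran | Brc1cc(OC)c2c(c1)O[C@H](c1ccc(OC)cc1)[C@H]2c1cc(OC)cc(OC)c1 | intermediate
18 | (R)-7-bromo-5-methoxy-2-(4-methoxyphenyl)chroman-4-one | Brc1cc(OC)c2c(c1)O[C@@H](c1ccc(OC)cc1)CC2=O | intermediate
19 | (R)-7-bromo-4,5-dimethoxy-2-(4-methoxyphenyl)-2H-chromene | Brc1cc(OC)c2c(c1)O[C@@H](c1ccc(OC)cc1)C=C2OC | intermediate
20 | (2S,3S)-3-[acetoxy(phenyl)-λ3-iodanyl]-7-bromo-4,4,5-trimethoxy-2-(4-methoxyphenyl)chromane (iodine trans to the C2 aryl group; C2 arranged as in 18) | Brc1cc(OC)c2c(c1)O[C@@H](c1ccc(OC)cc1)[C@H](I(OC(C)=O)c1ccccc1)C2(OC)OC | intermediate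
21 | methyl (2R,3R)-6-bromo-4-methoxy-2-(4-methoxyphenyl)-2,3-dihydrobenzofuran-3-carboxylate | Brc1cc(OC)c2c(c1)O[C@@H](c1ccc(OC)cc1)[C@@H]2C(=O)OC | intermediate
22 | (2R,3R)-6-bromo-4-methoxy-2-(4-methoxyphenyl)-2,3-dihydrobenzofuran-3-carboxylic acid | Brc1cc(OC)c2c(c1)O[C@@H](c1ccc(OC)cc1)[C@@H]2C(=O)O | intermediate
23 | 1,3-dioxoisoindolin-2-yl (2R,3R)-6-bromo-4-methoxy-2-(4-methoxyphenyl)-2,3-dihydrobenzofuran-3-carboxylate | Brc1cc(OC)c2c(c1)O[C@@H](c1ccc(OC)cc1)[C@@H]2C(=O)ON1C(=O)c2ccccc2C1=O | intermediate
24 | [(2S,3S)-3-(3,5-dimethoxyphenyl)-4-methoxy-2-(4-methoxyphenyl)-2,3-dihydrobenzofuran-6-yl]lithium | [Li]c1cc(OC)c2c(c1)O[C@H](c1ccc(OC)cc1)[C@H]2c1cc(OC)cc(OC)c1 | intermediate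
25 | [(2S,3S)-3-(3,5-dimethoxyphenyl)-4-methoxy-2-(4-methoxyphenyl)-2,3-dihydrobenzofuran-6-yl]zinc chloride | Cl[Zn]c1cc(OC)c2c(c1)O[C@H](c1ccc(OC)cc1)[C@H]2c1cc(OC)cc(OC)c1 | intermediate
26 | (2R,3R)-6-bromo-3-[(2S,3S)-3-(3,5-dimethoxyphenyl)-4-methoxy-2-(4-methoxyphenyl)-2,3-dihydrobenzofuran-6-yl]-4-methoxy-2-(4-methoxyphenyl)-2,3-dihydrobenzofuran | Brc1cc(OC)c2c(c1)O[C@@H](c1ccc(OC)cc1)[C@@H]2c1cc(OC)c2c(c1)O[C@H](c1ccc(OC)cc1)[C@H]2c1cc(OC)cc(OC)c1 | intermediate
27 | (E)-[2-(4-methoxyphenyl)ethenyl]boronic acid | COc1ccc(/C=C/B(O)O)cc1 | starting material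
28 | (2R,3R)-3-[(2S,3S)-3-(3,5-dimethoxyphenyl)-4-methoxy-2-(4-methoxyphenyl)-2,3-dihydrobenzofuran-6-yl]-4-methoxy-2-(4-methoxyphenyl)-6-[(E)-2-(4-methoxyphenyl)ethenyl]-2,3-dihydrobenzofuran (heptamethyl ether of the target) | COc1ccc(/C=C/c2cc(OC)c3c(c2)O[C@@H](c2ccc(OC)cc2)[C@@H]3c2cc(OC)c3c(c2)O[C@H](c2ccc(OC)cc2)[C@H]3c2cc(OC)cc(OC)c2)cc1 | intermediate
29 | (2R,3R)-3-[(2S,3S)-3-(3,5-dihydroxyphenyl)-4-hydroxy-2-(4-hydroxyphenyl)-2,3-dihydrobenzofuran-6-yl]-2-(4-hydroxyphenyl)-6-[(E)-2-(4-hydroxyphenyl)ethenyl]-2,3-dihydrobenzofuran-4-ol (CNP0248228.3) | Oc1ccc(/C=C/c2cc(O)c3c(c2)O[C@@H](c2ccc(O)cc2)[C@@H]3c2cc(O)c3c(c2)O[C@H](c2ccc(O)cc2)[C@H]3c2cc(O)cc(O)c2)cc1 | target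

## Step count and least certain steps

Total: 16 steps. Longest linear sequence: 12 steps (steps 1–9, then 14–16). Steps 1–4 are common to both units, and the (S) series (steps 5–9) should be run on two to three times the scale of the (R) series because 17 is used in excess in step 14.

**Step 6 (key step; step 11 is its mirror image).** Three processes are most likely to interfere.
- Migration of the C2 anisyl group, or plain elimination, in place of the benzo-ring shift. The anisyl group is itself a good migrating group and can lie anti to iodine, and either path ends in an aromatised chromone.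
- Acid-induced reversible ionisation of the benzylic C2–O bond, which would erode the enantiomeric purity set in step 5.
- Electrophilic attack of the iodine reagent on the anisole rings.

Fallback: a Wolff ring contraction, which forms the same C3–C3a bond by a different mechanism and without strong acid. It sets out from 8. Deprotonation and trifluoroacetylation (LiHMDS, THF, −78 °C; CF3CO2CH2CF3) give the α-trifluoroacetyl ketone F1. Detrifluoroacetylative diazo transfer (MsN3, Et3N, MeCN) gives the diazoketone F2. Irradiation in methanol makes the benzo ring migrate to the diazo carbon with loss of nitrogen, giving the ring-contracted ketene F3, which methanol traps as 11 together with its cis epimer F4. Equilibration (NaOMe, MeOH) converts F4 into 11, where the fallback rejoins the route; since C3 is reset in step 9, the mixture could also be carried on as such.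

**Step 14 (step 9 is the simpler test of the same reaction).** Four processes are most likely to interfere.
- Competing insertion of low-valent nickel into the aryl bromide of 23 or of the product, leading to biaryl coupling and oligomerisation. Nickel/bipyridine systems can also activate aryl bromides.
- Dimerisation or reduction of the stabilised benzylic radical.
- Incomplete exchange, or benzylic deprotonation, during the lithiation of 17.
- Consumption of an excess of the advanced nucleophile 25.

Fallback: remove the bromide before the radical coupling. It sets out from 21. Suzuki–Miyaura coupling with 27 (PdCl2(dppf), K2CO3, dioxane/H2O) gives the styryl ester F5. Saponification gives the acid F6, and esterification with N-hydroxyphthalimide gives the redox-active ester F7. The same nickel-catalysed coupling of F7 with 25 then gives 28 directly, where the fallback rejoins the route, bypassing 26 and step 15.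

**Step 5 (and step 10).** The most likely failures are insufficient enantioselectivity or slow conversion, because the peri 5-methoxy group hinders coordination of the carbonyl and the electron-rich boronic acid 7 protodeboronates readily. Slow loss of the aryl bromide to traces of zerovalent palladium is also possible.

Fallback: a racemic synthesis and resolution. It sets out from 4. Claisen–Schmidt condensation with 4-methoxybenzaldehyde (KOH, EtOH) gives the chalcone F8. Cyclisation (NaOAc, EtOH, reflux) gives the racemate of 8 and 18, which is separated by preparative chromatography on a chiral stationary phase. The fallback rejoins the route at 8 and 18, and because both antipodes are needed, nothing is discarded.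

**Step 16.** The most likely failures are listed here.
- Ionisation of the C2–O or C2′–O bond under the Lewis acid, with capture of the benzylic cation by the stilbene or by ring C (skeletal rearrangement).
- Addition of HBr to the alkene, or E/Z isomerisation.
- Incomplete cleavage of seven ethers.

Fallback: cleave the ethers before the alkene is present. It sets out from 26. BBr3 (CH2Cl2, −78 → 0 °C) gives the hexaphenol bromide F9, and acetylation (Ac2O, pyridine) gives the hexaacetate F10. Heck reaction with 4-acetoxystyrene (Pd(OAc)2, P(o-tol)3, Et3N, DMF, 100 °C) gives the heptaacetate F11. Mild methanolysis (K2CO3, MeOH, rt) releases 29, where the fallback rejoins the route.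

## Further compounds

F1 | step 6 | (2S)-7-bromo-5-methoxy-2-(4-methoxyphenyl)-3-(trifluoroacetyl)chroman-4-one (mixture at C3, largely enolised) | Brc1cc(OC)c2c(c1)O[C@H](c1ccc(OC)cc1)C(C(=O)C(F)(F)F)C2=O
F2 | step 6 | (2R)-7-bromo-3-diazo-5-methoxy-2-(4-methoxyphenyl)chroman-4-one (C2 arranged as in 8; the descriptor changes by priority only) | Brc1cc(OC)c2c(c1)O[C@H](c1ccc(OC)cc1)C(=[N+]=[N-])C2=O
F3 | step 6 | [6-bromo-4-methoxy-2-(4-methoxyphenyl)benzofuran-3(2H)-ylidene]methanone (ketene; C2 arranged as in 8) | Brc1cc(OC)c2c(c1)O[C@H](c1ccc(OC)cc1)C2=C=O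
F4 | step 6 | methyl (2S,3R)-6-bromo-4-methoxy-2-(4-methoxyphenyl)-2,3-dihydrobenzofuran-3-carboxylate (cis epimer of 11) | Brc1cc(OC)c2c(c1)O[C@H](c1ccc(OC)cc1)[C@@H]2C(=O)OC
F5 | step 14 | methyl (2R,3R)-4-methoxy-2-(4-methoxyphenyl)-6-[(E)-2-(4-methoxyphenyl)ethenyl]-2,3-dihydrobenzofuran-3-carboxylate | COc1ccc(/C=C/c2cc(OC)c3c(c2)O[C@@H](c2ccc(OC)cc2)[C@@H]3C(=O)OC)cc1
F6 | step 14 | (2R,3R)-4-methoxy-2-(4-methoxyphenyl)-6-[(E)-2-(4-methoxyphenyl)ethenyl]-2,3-dihydrobenzofuran-3-carboxylic acid | COc1ccc(/C=C/c2cc(OC)c3c(c2)O[C@@H](c2ccc(OC)cc2)[C@@H]3C(=O)O)cc1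
F7 | step 14 | 1,3-dioxoisoindolin-2-yl (2R,3R)-4-methoxy-2-(4-methoxyphenyl)-6-[(E)-2-(4-methoxyphenyl)ethenyl]-2,3-dihydrobenzofuran-3-carboxylate | COc1ccc(/C=C/c2cc(OC)c3c(c2)O[C@@H](c2ccc(OC)cc2)[C@@H]3C(=O)ON2C(=O)c3ccccc3C2=O)cc1
F8 | step 5 | (E)-1-(4-bromo-2-hydroxy-6-methoxyphenyl)-3-(4-methoxyphenyl)prop-2-en-1-one | COc1ccc(/C=C/C(=O)c2c(O)cc(Br)cc2OC)cc1
F9 | step 16 | (2R,3R)-6-bromo-3-[(2S,3S)-3-(3,5-dihydroxyphenyl)-4-hydroxy-2-(4-hydroxyphenyl)-2,3-dihydrobenzofuran-6-yl]-2-(4-hydroxyphenyl)-2,3-dihydrobenzofuran-4-ol | Brc1cc(O)c2c(c1)O[C@@H](c1ccc(O)cc1)[C@@H]2c1cc(O)c2c(c1)O[C@H](c1ccc(O)cc1)[C@H]2c1cc(O)cc(O)c1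
F10 | step 16 | hexaacetate of F9 | Brc1cc(OC(C)=O)c2c(c1)O[C@@H](c1ccc(OC(C)=O)cc1)[C@@H]2c1cc(OC(C)=O)c2c(c1)O[C@H](c1ccc(OC(C)=O)cc1)[C@H]2c1cc(OC(C)=O)cc(OC(C)=O)c1
F11 | step 16 | heptaacetate of 29 | CC(=O)Oc1ccc(/C=C/c2cc(OC(C)=O)c3c(c2)O[C@@H](c2ccc(OC(C)=O)cc2)[C@@H]3c2cc(OC(C)=O)c3c(c2)O[C@H](c2ccc(OC(C)=O)cc2)[C@H]3c2cc(OC(C)=O)cc(OC(C)=O)c2)cc1
A1 | alternative 1 | heptamethyl ether of the target (identical with 28) | COc1ccc(/C=C/c2cc(OC)c3c(c2)O[C@@H](c2ccc(OC)cc2)[C@@H]3c2cc(OC)c3c(c2)O[C@H](c2ccc(OC)cc2)[C@H]3c2cc(OC)cc(OC)c2)cc1
A2 | alternative 1 | open-chain diphenol diol: both dihydrofuran rings opened at O1–C2 and O1′–C2′, C3 and C3′ configured as in the target, either configuration at the two carbinol carbons | COc1ccc(/C=C/c2cc(O)c(c(OC)c2)[C@H](C(O)c2ccc(OC)cc2)c2cc(O)c(c(OC)c2)[C@@H](C(O)c2ccc(OC)cc2)c2cc(OC)cc(OC)c2)cc1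
A3 | alternative 2 | unit 1 bromide carrying at C3 the ring B phenol with a triisopropylsilyloxy group and a benzylic methyl ether side chain (either configuration at the ether carbon) | Brc1cc(OC)c2c(c1)O[C@@H](c1ccc(OC)cc1)[C@@H]2c1cc(O)c(C(OC)c2cc(OC)cc(OC)c2)c(O[Si](C(C)C)(C(C)C)C(C)C)c1
A4 | alternative 2 | 3-[(2R,3R)-6-bromo-4-methoxy-2-(4-methoxyphenyl)-2,3-dihydrobenzofuran-3-yl]cyclobut-2-en-1-one | Brc1cc(OC)c2c(c1)O[C@@H](c1ccc(OC)cc1)[C@@H]2C1=CC(=O)C1
A5 | alternative 2 | {[3-(3,5-dimethoxyphenyl)-3-methoxyprop-1-yn-1-yl]oxy}tri(propan-2-yl)silane (either configuration) | COC(C#CO[Si](C(C)C)(C(C)C)C(C)C)c1cc(OC)cc(OC)c1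
A6 | alternative 3 | target skeleton with free hydroxyl at C4 of ring A and six methyl ethers | COc1ccc(/C=C/c2cc(O)c3c(c2)O[C@@H](c2ccc(OC)cc2)[C@@H]3c2cc(OC)c3c(c2)O[C@H](c2ccc(OC)cc2)[C@H]3c2cc(OC)cc(OC)c2)cc1
A7 | alternative 3 | 2-methyl-4,5-dihydrofuran bearing at C3 the 5-(4-methoxyphenyl)-1,3-dioxopent-4-enyl chain, at C4 the unit 2 aryl group and at C5 the 4-methoxyphenyl group (ring stereocentres arranged as C3 and C2 of the target) | COc1ccc(/C=C/C(=O)CC(=O)C2=C(C)O[C@@H](c3ccc(OC)cc3)[C@@H]2c2cc(OC)c3c(c2)O[C@H](c2ccc(OC)cc2)[C@H]3c2cc(OC)cc(OC)c2)cc1
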